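**Plan**

Numbering used throughout: C1 lactone C=O, C2 its CH2, C3 the peroxy CH, C4 the lactone-bearing quaternary carbon, C5 the ring CH2, C6 the peroxy quaternary carbon, C7 onward the hexadecyl chain.
Retrosynthesis: (a) the chain is traced back to a C7≡C8 alkyne, a helper; (b) the lactone O–C4 bond and the dioxane C5–C6 bond are cut together; (c) the peroxide O–C3 bond is cut, leaving hydroperoxy ketal 6 (from hexadec-1-yne) and allylic mesylate 12.
Enabling feature: without O–C4 and C5–C6, C4=C5 is an isopropenyl group on the peroxy carbon C3, so C6–O–O–C3–C4=C5 is the peroxide counterpart of an isoprenol Prins substrate. The C1 carboxyl oxygen sits five atoms from C4, placed to quench the tertiary cation that ring closure creates there.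
Forward: the two arms are joined by O–C3 alkylation (step 8); in step 11 the 1,2-dioxane ring (C5–C6) and then the lactone ring (O–C4) close in one flask; step 12 saturates the alkyne.
Stereochemistry: C3 from a CBS reduction (R) followed by SN2 inversion (S); C6 from the chair transition state, where the slim alkynyl helper is axial and methyl equatorial; C4 from the cis ring fusion enforced by the short carboxyl tether.

Key step: step 11

Assumption: the mixed peroxyketals 13 to 18 are carried as mixtures of epimers at the ketal carbon (drawn without configuration there); this carbon becomes trigonal in step 11, so the mixture is of no consequence.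

**Route**

Step 1
Reactants: 1 hexadec-1-yne; 2 N-methoxy-N-methylacetamide
Product: 4 octadec-3-yn-2-one, via lithium hexadec-1-yn-1-ide 3 (not isolated)
Conditions: n-BuLi, THF, −78 °C; then 2, −78 to 0 °C; aq. NH4Cl
Reagents that add atoms: none
Why: Acylation of a lithium acetylide by a Weinreb amide, in which the chelated tetrahedral adduct holds until work-up so that addition should stop at the ynone.

Step 2
Reactants: 4 octadec-3-yn-2-one
Product: 5 2,2-dimethoxyoctadec-3-yne
Conditions: HC(OMe)3, MeOH, p-TsOH·H2O (cat.), rt; Et3N quench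
Reagents that add atoms: trimethyl orthoformate, COC(OC)OC
Why: Acid-catalysed ketalisation with an orthoester as dehydrating agent should convert the conjugated ynone into its dimethyl ketal without touching the triple bond.

Step 3
Reactants: 5 2,2-dimethoxyoctadec-3-yne
Product: 6 2-hydroperoxy-2-methoxyoctadec-3-yne (racemic)
Conditions: anhydrous H2O2 in Et2O (5 equiv), 10-camphorsulfonic acid (cat.), 0 °C; solid NaHCO3
Reagents that add atoms: hydrogen peroxide, OO
Why: Acid-catalysed perhydrolysis of a ketal (exchange of one OMe for OOH through the methoxy-oxocarbenium ion) should give the α-methoxy hydroperoxide, excess H2O2 and low temperature holding the reaction at single exchange; the new stereocentre forms racemic and is later destroyed.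

Step 4
Reactants: 7 3-(tert-butyldimethylsilyloxy)propanal; 8 isopropenylmagnesium bromide
Product: 9 rac-1-(tert-butyldimethylsilyloxy)-4-methylpent-4-en-3-ol
Conditions: THF, −78 to 0 °C; aq. NH4Cl
Reagents that add atoms: none
Why: Grignard addition of the isopropenyl nucleophile to the aldehyde should give the racemic allylic alcohol that carries C1 to C5.

Step 5
Reactants: 9 rac-1-(tert-butyldimethylsilyloxy)-4-methylpent-4-en-3-ol
Product: 10 1-(tert-butyldimethylsilyloxy)-4-methylpent-4-en-3-one
Conditions: Dess–Martin periodinane (1,1,1-triacetoxy-1,1-dihydro-1,2-benziodoxol-3(1H)-one), NaHCO3, CH2Cl2, 0 °C to rt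
Reagents that add atoms: none
Why: Buffered Dess–Martin oxidation should give the α-methylene ketone without double-bond migration or loss of the silyl ether.

Step 6
Reactants: 10 1-(tert-butyldimethylsilyloxy)-4-methylpent-4-en-3-one
Product: 11 (3R)-1-(tert-butyldimethylsilyloxy)-4-methylpent-4-en-3-ol
Conditions: (S)-Me-CBS catalyst [(S)-1-methyl-3,3-diphenyltetrahydro-1H,3H-pyrrolo[1,2-c][1,3,2]oxazaborole] (10 mol%), catecholborane, toluene, −78 °C; MeOH, then aq. NaOH wash
Reagents that add atoms: none
Why: Corey–Bakshi–Shibata reduction, in which the ketone binds the catalyst boron anti to the isopropenyl group (the large substituent) and the bound borane delivers hydride to the face that gives the (R)-alcohol, the low temperature suppressing hydroboration and conjugate reduction.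

Step 7
Reactants: 11 (3R)-1-(tert-butyldimethylsilyloxy)-4-methylpent-4-en-3-ol
Product: 12 (3R)-1-(tert-butyldimethylsilyloxy)-4-methylpent-4-en-3-yl methanesulfonate
Conditions: MsCl, Et3N, CH2Cl2, −30 °C; used at once without chromatography
Reagents that add atoms: methanesulfonyl chloride, CS(=O)(=O)Cl
Why: O-Sulfonylation leaves the C3–O bond untouched, so configuration is retained and a leaving group is in place.

Step 8
Reactants: 12 (3R)-1-(tert-butyldimethylsilyloxy)-4-methylpent-4-en-3-yl methanesulfonate; 6 2-hydroperoxy-2-methoxyoctadec-3-yne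
Product: 13 tert-butyl{[(3S)-3-[(2-methoxyoctadec-3-yn-2-yl)peroxy]-4-methylpent-4-en-1-yl]oxy}dimethylsilane
Conditions: CsOH·H2O, DMF, 0 °C
Reagents that add atoms: none
Why: Williamson-type SN2 O-alkylation of the caesium salt of an α-methoxy hydroperoxide (an α-effect nucleophile) by the secondary allylic mesylate should proceed with inversion at C3 to the (S)-peroxide, and because C1 is a silyl ether and not a carbonyl group no β-elimination can compete.

Step 9
Reactants: 13 tert-butyl{[(3S)-3-[(2-methoxyoctadec-3-yn-2-yl)peroxy]-4-methylpent-4-en-1-yl]oxy}dimethylsilane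
Product: 14 (3S)-3-[(2-methoxyoctadec-3-yn-2-yl)peroxy]-4-methylpent-4-en-1-ol
Conditions: Bu4NF, AcOH (1:1), THF, 0 °C to rt
Reagents that add atoms: none
Why: Fluoride-mediated cleavage of the silyl ether, buffered with AcOH to avoid base-induced Kornblum–DeLaMare fragmentation of the peroxide, should leave the fluoride-stable peroxyketal intact.

Step 10
Reactants: 14 (3S)-3-[(2-methoxyoctadec-3-yn-2-yl)peroxy]-4-methylpent-4-en-1-ol
Product: 16 (3S)-3-[(2-methoxyoctadec-3-yn-2-yl)peroxy]-4-methylpent-4-enoic acid, via β-peroxy aldehyde 15 (not isolated)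
Conditions: Dess–Martin periodinane, NaHCO3, CH2Cl2, 0 °C; then NaClO2, NaH2PO4, 2-methylbut-2-ene, t-BuOH/H2O, 0 °C; acid used crude
Reagents that add atoms: sodium chlorite, [Na+].[O-]Cl=O
Why: Dess–Martin oxidation followed at once by Pinnick oxidation keeps the β-peroxy aldehyde under non-basic conditions, so β-elimination of the peroxide is avoided, while 2-methylbut-2-ene takes up the hypochlorous acid before it can reach the alkene.

Step 11
Reactants: 16 (3S)-3-[(2-methoxyoctadec-3-yn-2-yl)peroxy]-4-methylpent-4-enoic acid
Product: 20 (1S,4S,6S)-4-(hexadec-1-yn-1-yl)-4,6-dimethyl-2,3,7-trioxabicyclo[4.3.0]nonan-8-one, via trimethylsilyl ester 17 (not isolated), via peroxycarbenium ion 18 (not isolated), via tertiary C4 cation 19 (not isolated)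
Conditions: N,O-bis(trimethylsilyl)acetamide (1.1 equiv), CH2Cl2, rt; then Me3SiOTf (0.3 equiv), −78 to −40 °C; aq. NaHCO3
Reagents that add atoms: none
Why: Proposed new method: catalytic Me3SiOTf removes the methoxy group of silyl ester 17 to give the conjugated peroxycarbenium ion 18, the terminal CH2 (C5) of the isopropenyl group attacks C6 to give the tertiary C4 cation 19, and the silyl ester carbonyl oxygen on the C3 arm captures C4 to form the O–C4 bond, the silyl group then leaving to take up the methoxide and regenerate the catalyst; the closest known reaction types are the Prins cyclization of isoprenol-type homoallylic alcohols with ketones and the Lewis-acid-mediated addition of peroxycarbenium ions to alkenes and allylsilanes. The dioxane ring closes through the C5–C6 bond in the 6-endo-trig mode (both carbons of the C4=C5 alkene end in the ring) by way of a chair transition state, and the lactone ring closes through the O–C4 bond in the 5-exo mode with respect to the same alkene. C6 is controlled by the geometry of 18: methyl, the bulkier group, lies trans to the O–O bond and becomes equatorial, the slim alkynyl group lies cis and becomes axial, and with the C3 arm equatorial this puts C2, the lactone oxygen and the alkynyl group on one face of the dioxane, as in the target. C4 is controlled by the tether: the oxygen is held by two atoms to C3 and can reach the cation only on the face cis to the C3 arm, which gives the cis ring fusion. The step needs ionisation at C–OMe rather than O–O, attack through C5 rather than C4, and capture of the cation before a hydride shift from C3 or proton loss; these are secured by the oxophilic silyl Lewis acid at low temperature, by the 1,1-disubstituted alkene that can give a tertiary cation only through six-ring closure, and by the intramolecular five-ring capture, while prior silylation of the acid keeps the medium free of protic acid that would lactonise the alkene directly.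

Step 12
Reactants: 20 (1S,4S,6S)-4-(hexadec-1-yn-1-yl)-4,6-dimethyl-2,3,7-trioxabicyclo[4.3.0]nonan-8-one
Product: 22 (1S,4R,6S)-4-hexadecyl-4,6-dimethyl-2,3,7-trioxabicyclo[4.3.0]nonan-8-one, via cis-alkenyl lactone 21 (not isolated)
Conditions: KO2CN=NCO2K (potassium azodicarboxylate, excess, in portions), AcOH, MeOH/CH2Cl2, 0 °C to rt
Reagents that add atoms: none
Why: Diimide reduction (concerted syn transfer of H2) should saturate the alkyne through the strained cis-alkene without touching the O–O bond or the lactone, and no stereocentre is affected (the descriptor at the peroxy quaternary carbon changes from S to R only because the CIP priorities change).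

**Compound list**

1 | hexadec-1-yne | C#CCCCCCCCCCCCCCC | starting material
2 | N-methoxy-N-methylacetamide | CC(=O)N(C)OC | starting material
3 | lithium hexadec-1-yn-1-ide | [Li]C#CCCCCCCCCCCCCCC | intermediate
4 | octadec-3-yn-2-one | CC(=O)C#CCCCCCCCCCCCCCC | intermediate
5 | 2,2-dimethoxyoctadec-3-yne | COC(C)(OC)C#CCCCCCCCCCCCCCC | intermediate
6 | 2-hydroperoxy-2-methoxyoctadec-3-yne (racemic) | COC(C)(OO)C#CCCCCCCCCCCCCCC | intermediate
7 | 3-(tert-butyldimethylsilyloxy)propanal | O=CCCO[Si](C)(C)C(C)(C)C | starting material
8 | isopropenylmagnesium bromide | CC(=C)[Mg]Br | starting material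
9 | rac-1-(tert-butyldimethylsilyloxy)-4-methylpent-4-en-3-ol | CC(=C)C(O)CCO[Si](C)(C)C(C)(C)C | intermediate
10 | 1-(tert-butyldimethylsilyloxy)-4-methylpent-4-en-3-one | CC(=C)C(=O)CCO[Si](C)(C)C(C)(C)C | intermediate
11 | (3R)-1-(tert-butyldimethylsilyloxy)-4-methylpent-4-en-3-ol | CC(=C)[C@H](O)CCO[Si](C)(C)C(C)(C)C | intermediate
12 | (3R)-1-(tert-butyldimethylsilyloxy)-4-methylpent-4-en-3-yl methanesulfonate | CC(=C)[C@H](OS(C)(=O)=O)CCO[Si](C)(C)C(C)(C)C | intermediate
13 | tert-butyl{[(3S)-3-[(2-methoxyoctadec-3-yn-2-yl)peroxy]-4-methylpent-4-en-1-yl]oxy}dimethylsilane (ketal carbon epimers) | CC(=C)[C@@H](OOC(C)(OC)C#CCCCCCCCCCCCCCC)CCO[Si](C)(C)C(C)(C)C | intermediate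
14 | (3S)-3-[(2-methoxyoctadec-3-yn-2-yl)peroxy]-4-methylpent-4-en-1-ol | CC(=C)[C@@H](OOC(C)(OC)C#CCCCCCCCCCCCCCC)CCO | intermediate
15 | (3S)-3-[(2-methoxyoctadec-3-yn-2-yl)peroxy]-4-methylpent-4-enal | CC(=C)[C@@H](OOC(C)(OC)C#CCCCCCCCCCCCCCC)CC=O | intermediate
16 | (3S)-3-[(2-methoxyoctadec-3-yn-2-yl)peroxy]-4-methylpent-4-enoic acid | CC(=C)[C@@H](OOC(C)(OC)C#CCCCCCCCCCCCCCC)CC(=O)O | intermediate
17 | trimethylsilyl (3S)-3-[(2-methoxyoctadec-3-yn-2-yl)peroxy]-4-methylpent-4-enoate | CC(=C)[C@@H](OOC(C)(OC)C#CCCCCCCCCCCCCCC)CC(=O)O[Si](C)(C)C | intermediate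
18 | peroxycarbenium ion formed from 17 by loss of methoxide | CC(=C)[C@@H](O[O+]=C(C)C#CCCCCCCCCCCCCCC)CC(=O)O[Si](C)(C)C | intermediate
19 | (3S,6S)-6-(hexadec-1-yn-1-yl)-4,6-dimethyl-3-[2-oxo-2-(trimethylsilyloxy)ethyl]-1,2-dioxan-4-ylium | CCCCCCCCCCCCCCC#C[C@]1(C)C[C+](C)[C@H](CC(=O)O[Si](C)(C)C)OO1 | intermediate
20 | (1S,4S,6S)-4-(hexadec-1-yn-1-yl)-4,6-dimethyl-2,3,7-trioxabicyclo[4.3.0]nonan-8-one | CCCCCCCCCCCCCCC#C[C@]1(C)C[C@]2(C)OC(=O)C[C@@H]2OO1 | intermediate
21 | (1S,4S,6S)-4-[(Z)-hexadec-1-en-1-yl]-4,6-dimethyl-2,3,7-trioxabicyclo[4.3.0]nonan-8-one | CCCCCCCCCCCCCC/C=C\[C@]1(C)C[C@]2(C)OC(=O)C[C@@H]2OO1 | intermediate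
22 | (1S,4R,6S)-4-hexadecyl-4,6-dimethyl-2,3,7-trioxabicyclo[4.3.0]nonan-8-one (bicyclic C1, C4, C6 are C3, C6, C4 of the plan numbering) | CCCCCCCCCCCCCCCC[C@]1(C)C[C@]2(C)OC(=O)C[C@@H]2OO1 | target

**Step count and risks**

Total steps: 12. Longest linear sequence: 9 steps (7 to 22, steps 4 to 12); the arm from 1 takes steps 1 to 3 and joins at step 8.

Step 11 (proposed new method). What may go wrong: ionisation at the O–O bond in place of the C–OMe bond (Hock-type cleavage of the allylic peroxide); a hydride shift from C3 or proton loss from the C4 cation before the carboxyl oxygen arrives; too little facial discrimination at C6. Fallback, from 11 back to 20, with the cascade divided into two closures of known type by changing the terminator to an allylsilane: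
- Alcohol 11 is converted into its allyl/alkoxide dianion (n-BuLi, N,N,N′,N′-tetramethylethylenediamine, Et2O, 0 °C) and silylated with Me3SiCl to bis-silyl compound F1.
- The O–Si bond of F1 is cleaved (K2CO3, MeOH) to give (R)-allylsilane alcohol F2.
- Mesylation as in step 7 gives mesylate F3, and alkylation of 6 as in step 8 gives peroxyketal F4.
- Me3SiOTf (cat.), CH2Cl2, −78 °C closes the dioxane by intramolecular attack of the allylsilane on the peroxycarbenium ion, through the same chair, to give 4-methylene-1,2-dioxane F5.
- Jones reagent (CrO3, H2SO4, acetone, 0 °C) removes the silyl ether and oxidises C1 to give acid F6.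
- Iodolactonisation (I2, NaHCO3, MeCN, 0 °C) closes the cis-fused lactone at C4 to give iodomethyl lactone F7.
- Bu3SnH with Et3B/air in toluene at 0 °C replaces iodine by hydrogen to give 20.

Step 8. What may go wrong: with the bulky tertiary peroxide anion, attack at the unhindered alkene terminus (allylic transposition), elimination, or ionisation of the allylic mesylate with loss of configuration. Fallback, from 12 back to 13: the C3–O bond is made with a small nucleophile and the ketal carbon is attached afterwards. Mesylate 12 is displaced by H2O2 (KOH, MeOH/THF, 0 °C), with inversion, to give (S)-hydroperoxide F8. F8 then exchanges with one methoxy group of ketal 5 (pyridinium p-toluenesulfonate, CH2Cl2, 0 °C) to give 13.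

Step 3. What may go wrong: exchange of the second methoxy group as well (geminal dihydroperoxide formation) or hydrolysis back to the ynone during isolation. Fallback, from 1 back to 6: the hydroperoxy ketal is made by ozonolysis instead of exchange. Sonogashira coupling of 1 with 2-bromopropene (PdCl2(PPh3)2, CuI, Et3N) gives enyne F9. Ozonolysis of its alkene, which reacts far faster than the alkyne, in CH2Cl2/MeOH at −78 °C, where methanol traps the carbonyl oxide, gives 6.

Further compounds
F1 | step 11 | tert-butyldimethyl{[(3R)-4-[(trimethylsilyl)methyl]-3-(trimethylsilyloxy)pent-4-en-1-yl]oxy}silane | C=C(C[Si](C)(C)C)[C@H](O[Si](C)(C)C)CCO[Si](C)(C)C(C)(C)C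
F2 | step 11 | (3R)-1-(tert-butyldimethylsilyloxy)-4-[(trimethylsilyl)methyl]pent-4-en-3-ol | C=C(C[Si](C)(C)C)[C@H](O)CCO[Si](C)(C)C(C)(C)C
F3 | step 11 | (3R)-1-(tert-butyldimethylsilyloxy)-4-[(trimethylsilyl)methyl]pent-4-en-3-yl methanesulfonate | C=C(C[Si](C)(C)C)[C@H](OS(C)(=O)=O)CCO[Si](C)(C)C(C)(C)C
F4 | step 11 | tert-butyl{[(3S)-3-[(2-methoxyoctadec-3-yn-2-yl)peroxy]-4-[(trimethylsilyl)methyl]pent-4-en-1-yl]oxy}dimethylsilane | C=C(C[Si](C)(C)C)[C@@H](OOC(C)(OC)C#CCCCCCCCCCCCCCC)CCO[Si](C)(C)C(C)(C)C
F5 | step 11 | (3S,6S)-3-[2-(tert-butyldimethylsilyloxy)ethyl]-6-(hexadec-1-yn-1-yl)-6-methyl-4-methylidene-1,2-dioxane | CCCCCCCCCCCCCCC#C[C@]1(C)CC(=C)[C@H](CCO[Si](C)(C)C(C)(C)C)OO1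
F6 | step 11 | 2-[(3S,6S)-6-(hexadec-1-yn-1-yl)-6-methyl-4-methylidene-1,2-dioxan-3-yl]acetic acid | CCCCCCCCCCCCCCC#C[C@]1(C)CC(=C)[C@H](CC(=O)O)OO1
F7 | step 11 | (1S,4S,6S)-4-(hexadec-1-yn-1-yl)-6-(iodomethyl)-4-methyl-2,3,7-trioxabicyclo[4.3.0]nonan-8-one | CCCCCCCCCCCCCCC#C[C@]1(C)C[C@]2(CI)OC(=O)C[C@@H]2OO1
F8 | step 8 | tert-butyl{[(3S)-3-hydroperoxy-4-methylpent-4-en-1-yl]oxy}dimethylsilane | CC(=C)[C@@H](OO)CCO[Si](C)(C)C(C)(C)C
F9 | step 3 | 2-methyloctadec-1-en-3-yne | C=C(C)C#CCCCCCCCCCCCCCC
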